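**Retrosynthetic overview**

1. Ring letters: A is the enal arene, B its trans dioxane (O1, C2, C3, O4), C the central arene, D the cis dioxane, E the catechol. The plan rests on C2 of ring B: it is benzylic to ring C and para to the ring C oxygen, so it can be ionised to a para-quinone methide, while C2, C3 and the hydroxymethyl carbon map onto the carboxyl, α and β carbons of D-serine.
2. Late stage: the enal comes from a ring A nitrile (iBu2AlH, then Wittig). Ring D comes from O–aryl closure at a ring C bromide, after the ring C phenol has opened a (2S,3S)-aryl glycidol (made from ethyl caffeate) at its benzylic carbon.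
3. Ring B: O1–C2 by acid-mediated quinone methide closure of an aryl glycerol β-aryl ether; the C2–ring C bond by arylmagnesium addition to a Weinreb amide; C3–O4 by Mitsunobu inversion of methyl (R)-glycerate from D-serine.
4. Order of ring formation: ring B (step 10), then ring D (step 16); rings A, C and E are bought as arenes.

Key step: step 10

Remark on the chemistry: the target is read as ring B trans (C2 S, C3 S) and ring D cis (aryl carbon R, hydroxymethyl carbon S). Carbinol 15 is carried as a mixture of epimers because both converge in step 10.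

**Route**

Step 1
Reactants: 1 3,4-dihydroxybenzonitrile
Product: 2 4-hydroxy-3-(methoxymethoxy)benzonitrile
Conditions: NaH (2.2 equiv), DMF, 0 °C; then MOMCl (1.0 equiv), −20 → 0 °C; aq. NH4Cl
Reagents that add atoms: chloromethyl methyl ether (MOMCl), COCCl
Why: Regioselective mono-O-alkylation of a catechol dianion: the 4-oxide is delocalised into the para nitrile, so one equivalent of MOMCl should be taken by the more nucleophilic 3-oxide, which leaves the hydroxyl para to the nitrile free for step 5.

Step 2
Reactants: 3 D-serine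
Product: 5 (R)-glyceric acid, via alpha-lactone 4 (not isolated)
Conditions: NaNO2, aq. H2SO4, 0 °C → rt
Reagents that add atoms: water, O
Why: Nitrous acid deamination of an α-amino acid: loss of N2 with participation of the carboxylate gives the α-lactone 4, which water opens at the same carbon, so two inversions should return the (R) configuration, and H2SO4 offers no competing nucleophilic counter-ion.

Step 3
Reactants: 5 (R)-glyceric acid
Product: 6 methyl (R)-glycerate
Conditions: MeOH, H2SO4 (cat.), reflux
Reagents that add atoms: methanol, CO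
Why: Fischer esterification in a large excess of methanol should convert the acid (and any self-esters formed on concentration) into the methyl ester without touching the stereocentre.

Step 4
Reactants: 6 methyl (R)-glycerate
Product: 7 methyl (R)-3-[(tert-butyldimethylsilyl)oxy]-2-hydroxypropanoate
Conditions: TBSCl (1.05 equiv), imidazole, CH2Cl2, 0 °C
Reagents that add atoms: tert-butyldimethylsilyl chloride (TBSCl), CC(C)(C)[Si](C)(C)Cl
Why: Silylation with one equivalent of TBSCl should go to the primary hydroxyl for steric reasons and leave the secondary α-hydroxyl free for the Mitsunobu reaction.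

Step 5
Reactants: 7 methyl (R)-3-[(tert-butyldimethylsilyl)oxy]-2-hydroxypropanoate; 2 4-hydroxy-3-(methoxymethoxy)benzonitrile
Product: 8 methyl (S)-3-[(tert-butyldimethylsilyl)oxy]-2-[4-cyano-2-(methoxymethoxy)phenoxy]propanoate
Conditions: PPh3, DIAD, THF, 0 °C → rt
Reagents that add atoms: none
Why: Mitsunobu etherification of an α-hydroxy ester with an acidic phenol (para nitrile) proceeds by SN2 displacement of the oxyphosphonium group, so the C3–O4 aryl ether bond should form with clean inversion to the (S) centre that becomes C3 of ring B.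

Step 6
Reactants: 8 methyl (S)-3-[(tert-butyldimethylsilyl)oxy]-2-[4-cyano-2-(methoxymethoxy)phenoxy]propanoate
Product: 9 (S)-3-[(tert-butyldimethylsilyl)oxy]-2-[4-cyano-2-(methoxymethoxy)phenoxy]-N-methoxy-N-methylpropanamide
Conditions: MeNH(OMe)·HCl, iPrMgCl, THF, −20 °C
Reagents that add atoms: N,O-dimethylhydroxylamine hydrochloride, CNOC.Cl
Why: Aminolysis of the ester by the chloromagnesium amide of N,O-dimethylhydroxylamine (Weinreb amide formation) is fast at −20 °C, where the aryl nitrile is inert and the α-aryloxy centre should not epimerise because iPrMgCl is consumed by the amine salt as it is added.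

Step 7
Reactants: 10 2-bromo-4-iodophenol
Product: 11 2-bromo-4-iodo-1-(methoxymethoxy)benzene
Conditions: MOMCl, iPr2NEt, CH2Cl2, 0 °C → rt
Reagents that add atoms: chloromethyl methyl ether (MOMCl), COCCl
Why: Standard acetal protection of a phenol (Williamson-type alkylation with MOMCl and a hindered amine base); the MOM group survives the arylmagnesium chemistry and comes off under the acid of step 10.

Step 8
Reactants: 11 2-bromo-4-iodo-1-(methoxymethoxy)benzene; 9 (S)-3-[(tert-butyldimethylsilyl)oxy]-2-[4-cyano-2-(methoxymethoxy)phenoxy]-N-methoxy-N-methylpropanamide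
Product: 14 4-{[(2S)-1-[3-bromo-4-(methoxymethoxy)phenyl]-3-[(tert-butyldimethylsilyl)oxy]-1-oxopropan-2-yl]oxy}-3-(methoxymethoxy)benzonitrile, via arylmagnesium chloride 12 (not isolated), via magnesium hemiaminal 13 (not isolated)
Conditions: 11, iPrMgCl·LiCl, THF, −20 °C; then 9, −20 → 0 °C; aq. NH4Cl
Reagents that add atoms: none
Why: Iodine–magnesium exchange is far faster than bromine–magnesium exchange at −20 °C, so 12 should form with the bromide intact (meta to magnesium, so no aryne), and its addition to the Weinreb amide stops at the chelated hemiaminal 13, which releases the ketone only on quench (Weinreb ketone synthesis), while the aryl nitrile is too slow an electrophile at 0 °C.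

Step 9
Reactants: 14 4-{[(2S)-1-[3-bromo-4-(methoxymethoxy)phenyl]-3-[(tert-butyldimethylsilyl)oxy]-1-oxopropan-2-yl]oxy}-3-(methoxymethoxy)benzonitrile
Product: 15 4-{[(2S)-1-[3-bromo-4-(methoxymethoxy)phenyl]-3-[(tert-butyldimethylsilyl)oxy]-1-hydroxypropan-2-yl]oxy}-3-(methoxymethoxy)benzonitrile (both C1 epimers)
Conditions: NaBH4, THF/MeOH, −40 → −20 °C
Reagents that add atoms: none
Why: Borohydride reduction of the aryl ketone is fast at low temperature, which limits base contact of the α-aryloxy centre; the new carbinol centre is left uncontrolled on purpose, since both epimers converge in step 10.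

Step 10
Reactants: 15 4-{[(2S)-1-[3-bromo-4-(methoxymethoxy)phenyl]-3-[(tert-butyldimethylsilyl)oxy]-1-hydroxypropan-2-yl]oxy}-3-(methoxymethoxy)benzonitrile (both C1 epimers)
Product: 18 (2S,3S)-3-(3-bromo-4-hydroxyphenyl)-2-(hydroxymethyl)-2,3-dihydro-1,4-benzodioxine-6-carbonitrile (trans ring B), via deprotected tetraol 16 (not isolated), via para-quinone methide 17 (not isolated)
Conditions: HCl (about 1 M, from aq. conc. HCl in MeOH, 1:9), 0 °C → rt, stopped as soon as the cis isomer is consumed
Reagents that add atoms: none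
Why: Dilute methanolic HCl first solvolyses both MOM acetals and the TBS ether to give 16 and then protonates the benzylic hydroxyl, whose departure as water is pushed by the para hydroxyl of ring C and gives the O-protonated para-quinone methide 17; this is the acid-mediated quinone methide cyclisation of aryl glycerol β-aryl ethers, a known way to trans-2-aryl-3-hydroxymethyl-1,4-benzodioxanes. The ring A hydroxyl meta to the nitrile, tethered through C4a–O4–C3, adds to the exocyclic carbon of 17 in a 6-exo-trig oxa-1,6-addition that forms O1–C2, closes ring B and re-aromatises ring C. The adduct is again a para-hydroxybenzyl aryl ether and re-ionises under the same acid, so the new C2 centre is set under thermodynamic control by the fixed C3 centre: both epimers of 15 and any cis isomer should funnel to the trans ring (C2 S, C3 S), in which the C2 aryl and C3 hydroxymethyl groups are both equatorial. The step needs this trans selectivity without loss of the C3 configuration, and that is secured because no bond to C3 is broken as long as the intramolecular six-membered closure outruns tautomerisation of 17 to the enol ether, which the low temperature and short exposure favour. Attack by the C3 hydroxymethyl oxygen is no competitor, since it would need a four-membered oxetane, methanol adducts at C2 re-ionise into the same manifold, and the dilute aqueous acid should leave the nitrile untouched.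

Step 11
Reactants: 19 ethyl caffeate
Product: 20 ethyl (E)-3-[3,4-bis(allyloxy)phenyl]prop-2-enoate
Conditions: allyl bromide, K2CO3, DMF, 50 °C
Reagents that add atoms: allyl bromide, C=CCBr
Why: Williamson allylation of both phenols; allyl ethers tolerate base, hydride, copper catalysis and heat to 110 °C and can be removed at the end without acid.

Step 12
Reactants: 20 ethyl (E)-3-[3,4-bis(allyloxy)phenyl]prop-2-enoate
Product: 21 (E)-3-[3,4-bis(allyloxy)phenyl]prop-2-en-1-ol
Conditions: iBu2AlH (DIBAL-H), CH2Cl2, −78 → 0 °C; aq. potassium sodium tartrate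
Reagents that add atoms: none
Why: 1,2-Reduction of the α,β-unsaturated ester by iBu2AlH should give the (E)-allylic alcohol with the alkene geometry unchanged.

Step 13
Reactants: 21 (E)-3-[3,4-bis(allyloxy)phenyl]prop-2-en-1-ol
Product: 22 [(2S,3S)-3-[3,4-bis(allyloxy)phenyl]oxiran-2-yl]methanol
Conditions: Ti(OiPr)4 (10 mol%), L-(+)-diethyl tartrate (12 mol%), tBuOOH, 4 Å MS, CH2Cl2, −20 °C
Reagents that add atoms: tert-butyl hydroperoxide, CC(C)(C)OO
Why: Sharpless asymmetric epoxidation (catalytic version with molecular sieves): with L-(+)-diethyl tartrate the oxygen is delivered to the face of the (E)-allylic alcohol that gives the (2S,3S)-epoxide, so both centres of the later ring D are set by reagent control, and the isolated allyl ether alkenes are not epoxidised by this allylic-alcohol-directed system.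

Step 14
Reactants: 18 (2S,3S)-3-(3-bromo-4-hydroxyphenyl)-2-(hydroxymethyl)-2,3-dihydro-1,4-benzodioxine-6-carbonitrile; 22 [(2S,3S)-3-[3,4-bis(allyloxy)phenyl]oxiran-2-yl]methanol
Product: 23 (2S,3S)-3-{4-[(1R,2S)-1-[3,4-bis(allyloxy)phenyl]-2,3-dihydroxypropoxy]-3-bromophenyl}-2-(hydroxymethyl)-2,3-dihydro-1,4-benzodioxine-6-carbonitrile
Conditions: Cs2CO3 (0.3 equiv), DMF, 70 °C
Reagents that add atoms: none
Why: Base-catalysed opening of a 2,3-epoxy alcohol by a phenoxide: only the phenol of 18 is deprotonated by the carbonate, and it should attack the benzylic C3 of the epoxide (activated electronically and remote from the hydroxymethyl group) in an SN2 manner, so C2' of ring D is formed with inversion (S to R) and the epoxide C2 becomes the (S) carbinol unchanged.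

Step 15
Reactants: 23 (2S,3S)-3-{4-[(1R,2S)-1-[3,4-bis(allyloxy)phenyl]-2,3-dihydroxypropoxy]-3-bromophenyl}-2-(hydroxymethyl)-2,3-dihydro-1,4-benzodioxine-6-carbonitrile
Product: 24 bis(tert-butyldiphenylsilyl) ether of 23 at both primary hydroxyls (secondary hydroxyl free)
Conditions: TBDPSCl (2.3 equiv), imidazole, CH2Cl2, 0 °C → rt
Reagents that add atoms: tert-butyldiphenylsilyl chloride (TBDPSCl), CC(C)(C)[Si](Cl)(c1ccccc1)c1ccccc1
Why: TBDPSCl silylates the two primary hydroxyls selectively and leaves the hindered secondary hydroxyl free for ring closure; the bulky diphenylsilyl group is chosen because it migrates to a neighbouring alkoxide much less readily than TBS.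

Step 16
Reactants: 24 bis(tert-butyldiphenylsilyl) ether of 23
Product: 25 (2S,3S)-3-[(2R,3S)-2-[3,4-bis(allyloxy)phenyl]-3-{[(tert-butyldiphenylsilyl)oxy]methyl}-2,3-dihydro-1,4-benzodioxin-6-yl]-2-{[(tert-butyldiphenylsilyl)oxy]methyl}-2,3-dihydro-1,4-benzodioxine-6-carbonitrile
Conditions: CuI (10 mol%), 1,10-phenanthroline (20 mol%), Cs2CO3 (2 equiv), toluene, 110 °C
Reagents that add atoms: none
Why: Intramolecular Ullmann-type C–O coupling: monovalent copper with phenanthroline inserts into the aryl bromide ortho to the ether oxygen and the secondary alkoxide closes the six-membered ring D, and since no bond at C3' or C2' is broken both centres are retained and the ring should be cis.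

Step 17
Reactants: 25 ring A–E nitrile
Product: 27 (2S,3S)-3-[(2R,3S)-2-[3,4-bis(allyloxy)phenyl]-3-{[(tert-butyldiphenylsilyl)oxy]methyl}-2,3-dihydro-1,4-benzodioxin-6-yl]-2-{[(tert-butyldiphenylsilyl)oxy]methyl}-2,3-dihydro-1,4-benzodioxine-6-carbaldehyde, via N-aluminoaldimine 26 (not isolated)
Conditions: iBu2AlH (DIBAL-H), toluene, −78 °C; then aq. potassium sodium tartrate and pH 5 acetate buffer, 0 °C
Reagents that add atoms: water, O
Why: iBu2AlH adds once to the aryl nitrile to give the aluminium aldimine 26, stable at −78 °C, which is hydrolysed to the aldehyde under buffered conditions that do not ionise the benzylic aryl ethers.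

Step 18
Reactants: 27 ring A–E aldehyde
Product: 28 (E)-3-[(2S,3S)-3-[(2R,3S)-2-[3,4-bis(allyloxy)phenyl]-3-{[(tert-butyldiphenylsilyl)oxy]methyl}-2,3-dihydro-1,4-benzodioxin-6-yl]-2-{[(tert-butyldiphenylsilyl)oxy]methyl}-2,3-dihydro-1,4-benzodioxin-6-yl]prop-2-enal
Conditions: Ph3P=CHCHO (1.5 equiv), toluene, 80 °C
Reagents that add atoms: (triphenylphosphoranylidene)acetaldehyde, O=CC=P(c1ccccc1)(c1ccccc1)c1ccccc1
Why: Wittig olefination with the stabilised formylmethylene ylide should give the (E)-enal selectively (thermodynamic control of the oxaphosphetane), the product enal being less reactive toward the ylide than the aryl aldehyde.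

Step 19
Reactants: 28 bis-silyl bis-allyl enal
Product: 29 (E)-3-[(2S,3S)-3-[(2R,3S)-2-[3,4-bis(allyloxy)phenyl]-3-(hydroxymethyl)-2,3-dihydro-1,4-benzodioxin-6-yl]-2-(hydroxymethyl)-2,3-dihydro-1,4-benzodioxin-6-yl]prop-2-enal
Conditions: Bu4NF, AcOH (1:1), THF, 0 °C → rt
Reagents that add atoms: none
Why: Fluoride cleaves both primary silyl ethers, and buffering with acetic acid keeps the medium near neutral so that the enal should be untouched.

Step 20
Reactants: 29 bis-allyl enal diol
Product: 30 (E)-3-[(2S,3S)-3-[(2R,3S)-2-(3,4-dihydroxyphenyl)-3-(hydroxymethyl)-2,3-dihydro-1,4-benzodioxin-6-yl]-2-(hydroxymethyl)-2,3-dihydro-1,4-benzodioxin-6-yl]prop-2-enal (CNP0302404.1)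
Conditions: Pd(PPh3)4 (5 mol%), N-methylaniline (6 equiv), THF, rt, argon
Reagents that add atoms: none
Why: Tsuji–Trost deallylation: zerovalent palladium ionises the aryl allyl ethers to π-allyl complexes that the weakly basic N-methylaniline captures, so the catechol is released at room temperature without acid or strong base, conditions under which the enal and the now para-hydroxybenzylic cis ring D (prone to acid epimerisation) should survive.

**Compound list**

1 | 3,4-dihydroxybenzonitrile | N#Cc1ccc(O)c(O)c1 | starting material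
2 | 4-hydroxy-3-(methoxymethoxy)benzonitrile | N#Cc1ccc(O)c(OCOC)c1 | intermediate
3 | D-serine, (R)-2-amino-3-hydroxypropanoic acid | N[C@H](CO)C(=O)O | starting material
4 | (S)-3-(hydroxymethyl)oxiran-2-one (α-lactone) | O=C1O[C@H]1CO | intermediate
5 | (R)-glyceric acid | O[C@H](CO)C(=O)O | intermediate
6 | methyl (R)-glycerate | O[C@H](CO)C(=O)OC | intermediate
7 | methyl (R)-3-[(tert-butyldimethylsilyl)oxy]-2-hydroxypropanoate | O[C@H](CO[Si](C)(C)C(C)(C)C)C(=O)OC | intermediate
8 | methyl (S)-3-[(tert-butyldimethylsilyl)oxy]-2-[4-cyano-2-(methoxymethoxy)phenoxy]propanoate | N#Cc1ccc(O[C@@H](CO[Si](C)(C)C(C)(C)C)C(=O)OC)c(OCOC)c1 | intermediate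
9 | (S)-3-[(tert-butyldimethylsilyl)oxy]-2-[4-cyano-2-(methoxymethoxy)phenoxy]-N-methoxy-N-methylpropanamide | N#Cc1ccc(O[C@@H](CO[Si](C)(C)C(C)(C)C)C(=O)N(C)OC)c(OCOC)c1 | intermediate
10 | 2-bromo-4-iodophenol | Oc1ccc(I)cc1Br | starting material
11 | 2-bromo-4-iodo-1-(methoxymethoxy)benzene | COCOc1ccc(I)cc1Br | intermediate
12 | [3-bromo-4-(methoxymethoxy)phenyl]magnesium chloride, LiCl complex | COCOc1ccc([Mg]Cl)cc1Br.[Li+].[Cl-] | intermediate
13 | chloromagnesium hemiaminal from 9 and 12 (hemiaminal carbon undefined, C2 S) | N#Cc1ccc(O[C@@H](CO[Si](C)(C)C(C)(C)C)C(O[Mg]Cl)(N(C)OC)c2ccc(OCOC)c(Br)c2)c(OCOC)c1 | intermediate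
14 | 4-{[(2S)-1-[3-bromo-4-(methoxymethoxy)phenyl]-3-[(tert-butyldimethylsilyl)oxy]-1-oxopropan-2-yl]oxy}-3-(methoxymethoxy)benzonitrile | N#Cc1ccc(O[C@@H](CO[Si](C)(C)C(C)(C)C)C(=O)c2ccc(OCOC)c(Br)c2)c(OCOC)c1 | intermediate
15 | 4-{[(2S)-1-[3-bromo-4-(methoxymethoxy)phenyl]-3-[(tert-butyldimethylsilyl)oxy]-1-hydroxypropan-2-yl]oxy}-3-(methoxymethoxy)benzonitrile, both C1 epimers | N#Cc1ccc(O[C@@H](CO[Si](C)(C)C(C)(C)C)C(O)c2ccc(OCOC)c(Br)c2)c(OCOC)c1 | intermediate
16 | 4-{[(2S)-1-(3-bromo-4-hydroxyphenyl)-1,3-dihydroxypropan-2-yl]oxy}-3-hydroxybenzonitrile, both C1 epimers | N#Cc1ccc(O[C@@H](CO)C(O)c2ccc(O)c(Br)c2)c(O)c1 | intermediate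
17 | 4-{[1-(3-bromo-4-oxocyclohexa-2,5-dien-1-ylidene)-3-hydroxypropan-2-yl]oxy}-3-hydroxybenzonitrile, para-quinone methide (serine-derived carbon spatially unchanged, formally R by priority change) | N#Cc1ccc(O[C@@H](CO)C=C2C=CC(=O)C(Br)=C2)c(O)c1 | intermediate
18 | (2S,3S)-3-(3-bromo-4-hydroxyphenyl)-2-(hydroxymethyl)-2,3-dihydro-1,4-benzodioxine-6-carbonitrile | N#Cc1ccc2c(c1)O[C@@H](c1ccc(O)c(Br)c1)[C@H](CO)O2 | intermediate
19 | ethyl caffeate, ethyl (E)-3-(3,4-dihydroxyphenyl)prop-2-enoate | CCOC(=O)/C=C/c1ccc(O)c(O)c1 | starting material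
20 | ethyl (E)-3-[3,4-bis(allyloxy)phenyl]prop-2-enoate | CCOC(=O)/C=C/c1ccc(OCC=C)c(OCC=C)c1 | intermediate
21 | (E)-3-[3,4-bis(allyloxy)phenyl]prop-2-en-1-ol | OC/C=C/c1ccc(OCC=C)c(OCC=C)c1 | intermediate
22 | [(2S,3S)-3-[3,4-bis(allyloxy)phenyl]oxiran-2-yl]methanol | OC[C@@H]1O[C@H]1c1ccc(OCC=C)c(OCC=C)c1 | intermediate
23 | (2S,3S)-3-{4-[(1R,2S)-1-[3,4-bis(allyloxy)phenyl]-2,3-dihydroxypropoxy]-3-bromophenyl}-2-(hydroxymethyl)-2,3-dihydro-1,4-benzodioxine-6-carbonitrile | N#Cc1ccc2c(c1)O[C@@H](c1ccc(O[C@H](c3ccc(OCC=C)c(OCC=C)c3)[C@@H](O)CO)c(Br)c1)[C@H](CO)O2 | intermediate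
24 | bis(tert-butyldiphenylsilyl) ether of 23 at both primary hydroxyls | N#Cc1ccc2c(c1)O[C@@H](c1ccc(O[C@H](c3ccc(OCC=C)c(OCC=C)c3)[C@@H](O)CO[Si](c3ccccc3)(c3ccccc3)C(C)(C)C)c(Br)c1)[C@H](CO[Si](c1ccccc1)(c1ccccc1)C(C)(C)C)O2 | intermediate
25 | (2S,3S)-3-[(2R,3S)-2-[3,4-bis(allyloxy)phenyl]-3-{[(tert-butyldiphenylsilyl)oxy]methyl}-2,3-dihydro-1,4-benzodioxin-6-yl]-2-{[(tert-butyldiphenylsilyl)oxy]methyl}-2,3-dihydro-1,4-benzodioxine-6-carbonitrile | N#Cc1ccc2c(c1)O[C@@H](c1ccc3c(c1)O[C@@H](CO[Si](c1ccccc1)(c1ccccc1)C(C)(C)C)[C@@H](c1ccc(OCC=C)c(OCC=C)c1)O3)[C@H](CO[Si](c1ccccc1)(c1ccccc1)C(C)(C)C)O2 | intermediate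
26 | N-(diisobutylalumino)aldimine of 27 | CC(C)C[Al](CC(C)C)N=Cc1ccc2c(c1)O[C@@H](c1ccc3c(c1)O[C@@H](CO[Si](c1ccccc1)(c1ccccc1)C(C)(C)C)[C@@H](c1ccc(OCC=C)c(OCC=C)c1)O3)[C@H](CO[Si](c1ccccc1)(c1ccccc1)C(C)(C)C)O2 | intermediate
27 | 6-carbaldehyde corresponding to nitrile 25 | O=Cc1ccc2c(c1)O[C@@H](c1ccc3c(c1)O[C@@H](CO[Si](c1ccccc1)(c1ccccc1)C(C)(C)C)[C@@H](c1ccc(OCC=C)c(OCC=C)c1)O3)[C@H](CO[Si](c1ccccc1)(c1ccccc1)C(C)(C)C)O2 | intermediate
28 | (E)-enal, bis-TBDPS, bis-allyl protected | O=C/C=C/c1ccc2c(c1)O[C@@H](c1ccc3c(c1)O[C@@H](CO[Si](c1ccccc1)(c1ccccc1)C(C)(C)C)[C@@H](c1ccc(OCC=C)c(OCC=C)c1)O3)[C@H](CO[Si](c1ccccc1)(c1ccccc1)C(C)(C)C)O2 | intermediate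
29 | (E)-enal diol, bis-allyl protected | O=C/C=C/c1ccc2c(c1)O[C@@H](c1ccc3c(c1)O[C@@H](CO)[C@@H](c1ccc(OCC=C)c(OCC=C)c1)O3)[C@H](CO)O2 | intermediate
30 | (E)-3-[(2S,3S)-3-[(2R,3S)-2-(3,4-dihydroxyphenyl)-3-(hydroxymethyl)-2,3-dihydro-1,4-benzodioxin-6-yl]-2-(hydroxymethyl)-2,3-dihydro-1,4-benzodioxin-6-yl]prop-2-enal | O=C/C=C/c1ccc2c(c1)O[C@@H](c1ccc3c(c1)O[C@@H](CO)[C@@H](c1ccc(O)c(O)c1)O3)[C@H](CO)O2 | target

**Totals**

Total step count: 20.
Longest linear sequence: 15 steps (D-serine 3 to target 30 through steps 2–6, 8–10 and 14–20).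

**Steps most likely to fail**

Step 10 (key step). The bromine meta to the benzylic carbon and the β-aryloxy group both retard ionisation of the carbinol. Long acid exposure could then let the quinone methide tautomerise to the enol ether, which erodes the C3 configuration, or let the nitrile undergo Pinner methanolysis. The fallback brings the bromine in after ring B is closed. It sets out from compound 9. Commercial 1-bromo-4-(methoxymethoxy)benzene would be converted with Mg in THF into [4-(methoxymethoxy)phenyl]magnesium bromide F1. Addition of F1 to 9 would pass through the bromomagnesium hemiaminal F2 to the bromine-free ketone F3. NaBH4 would reduce F3 to the carbinol F4. The acid treatment of step 10 would then run through the bromine-free tetraol F5 and the more easily formed quinone methide F6 to the trans phenol F7. Electrophilic bromination of F7 with NBS (1.0 equiv, MeCN, 0 °C) should go ortho to the free hydroxyl, the para position being blocked and the two ortho positions equivalent, and the route is rejoined at compound 18.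

Step 14. The phenoxide may attack C2 of the epoxy alcohol, or the terminal carbon after Payne migration of the epoxide; partial SN1 opening at the electron-rich benzylic carbon would blur the inversion; and the labile epoxide may decompose on heating. The fallback removes the free hydroxyl from the electrophile before the C–O bond is made. It sets out from compound 22, which would be silylated (TBDPSCl, imidazole) to the silyl glycidyl ether F8. In F8 epoxide migration is impossible and C2 is shielded. Opening of F8 with phenol 18 (Cs2CO3, DMF) would give the mono-silylated diol F9. Silylation of the remaining primary hydroxyl of F9 (TBDPSCl, imidazole) rejoins the route at compound 24.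

Step 16. The hindered secondary alkoxide may couple slowly at copper, so that protodebromination competes, and silyl migration to the alkoxide could expose the primary oxygen and lead to a seven-membered ether. The fallback changes the metal and the bond-forming mechanism to a Buchwald–Hartwig-type etherification. It sets out from compound 24 and uses Pd(OAc)2 with 2-(di-tert-butylphosphino)-1,1'-binaphthyl and Cs2CO3 in toluene at 70 °C. Oxidative addition of the aryl bromide to zerovalent palladium and C–O reductive elimination from the arylpalladium alkoxide occur at lower temperature than the copper cycle. It comes back to the route at compound 25 and makes no new compound.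

**Further compounds**

F1 | step 10 | [4-(methoxymethoxy)phenyl]magnesium bromide | COCOc1ccc([Mg]Br)cc1
F2 | step 10 | bromomagnesium hemiaminal from 9 and F1 | N#Cc1ccc(O[C@@H](CO[Si](C)(C)C(C)(C)C)C(O[Mg]Br)(N(C)OC)c2ccc(OCOC)cc2)c(OCOC)c1
F3 | step 10 | 4-{[(2S)-3-[(tert-butyldimethylsilyl)oxy]-1-[4-(methoxymethoxy)phenyl]-1-oxopropan-2-yl]oxy}-3-(methoxymethoxy)benzonitrile | N#Cc1ccc(O[C@@H](CO[Si](C)(C)C(C)(C)C)C(=O)c2ccc(OCOC)cc2)c(OCOC)c1
F4 | step 10 | 4-{[(2S)-3-[(tert-butyldimethylsilyl)oxy]-1-hydroxy-1-[4-(methoxymethoxy)phenyl]propan-2-yl]oxy}-3-(methoxymethoxy)benzonitrile, both C1 epimers | N#Cc1ccc(O[C@@H](CO[Si](C)(C)C(C)(C)C)C(O)c2ccc(OCOC)cc2)c(OCOC)c1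
F5 | step 10 | 4-{[(2S)-1,3-dihydroxy-1-(4-hydroxyphenyl)propan-2-yl]oxy}-3-hydroxybenzonitrile, both C1 epimers | N#Cc1ccc(O[C@@H](CO)C(O)c2ccc(O)cc2)c(O)c1
F6 | step 10 | 3-hydroxy-4-{[3-hydroxy-1-(4-oxocyclohexa-2,5-dien-1-ylidene)propan-2-yl]oxy}benzonitrile, para-quinone methide | N#Cc1ccc(O[C@@H](CO)C=C2C=CC(=O)C=C2)c(O)c1
F7 | step 10 | (2S,3S)-2-(hydroxymethyl)-3-(4-hydroxyphenyl)-2,3-dihydro-1,4-benzodioxine-6-carbonitrile | N#Cc1ccc2c(c1)O[C@@H](c1ccc(O)cc1)[C@H](CO)O2
F8 | step 14 | tert-butyl{[(2S,3S)-3-[3,4-bis(allyloxy)phenyl]oxiran-2-yl]methoxy}diphenylsilane | CC(C)(C)[Si](OC[C@@H]1O[C@H]1c1ccc(OCC=C)c(OCC=C)c1)(c1ccccc1)c1ccccc1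
F9 | step 14 | (2S,3S)-3-{4-[(1R,2S)-1-[3,4-bis(allyloxy)phenyl]-3-[(tert-butyldiphenylsilyl)oxy]-2-hydroxypropoxy]-3-bromophenyl}-2-(hydroxymethyl)-2,3-dihydro-1,4-benzodioxine-6-carbonitrile | N#Cc1ccc2c(c1)O[C@@H](c1ccc(O[C@H](c3ccc(OCC=C)c(OCC=C)c3)[C@@H](O)CO[Si](c3ccccc3)(c3ccccc3)C(C)(C)C)c(Br)c1)[C@H](CO)O2
F0 | step 16 | none | none
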